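**Retrosynthetic overview**

1. The sn-3 hydroxyl is unmasked last from a PMB ether. The ester C–O bond at glycerol C2 divides the target into acid 14 and alcohol 18; (S)-solketal 15 supplies the only stereocentre.
2. Acid 14 comes from terminal alkyne 12 (Zr-catalysed methylalumination/CO2 sets the E-enoate), 12 from enone 9 (temporary oxygen on ring C3), and 9 from vinylogous ester 5 plus Grignard 7 (Stork–Danheiser).
3. Key disconnection: cyclohexene bonds C2–C3 and C5–C6 (C1 bears the chain, C2 the methyl, C6 the gem-dimethyl). Dione 4 comes from 2-methylpentan-3-one 1 and methyl acrylate 2 by a one-pot Michael–Claisen [3+3] annulation.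
4. Enabling feature: ring C1 lies between the methyl-bearing C2 and the quaternary C6. Written as a ketone carbonyl, it makes C2 and C6 the two α-carbons of one acyclic ketone, and the C3–C4–C5 trimethylene becomes the three carbons of an acrylate (C3 at acyl level, removed in steps 4–5).
5. Ring order: the single carbocycle is made in step 1; no other ring of the target is formed (the dioxolane of 15 is only a protecting group).

Key step: step 1

Remark: the glycerol unit is read as 1-O-acetyl-2-O-acyl-sn-glycerol, (S) at C2. The diketo form of 4 and compounds 8 and 10 are racemic at centres that the route later destroys.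

**Fragment A (acid 14)**

Step 1
Reactants: 1 2-methylpentan-3-one; 2 methyl acrylate
Product: 4 2,4,4-trimethylcyclohexane-1,3-dione, via Michael adduct 3 (not isolated)
Conditions: KOtBu (1.2 equiv), THF, 0 °C to reflux; then 2 M HCl
Reagents that add atoms: none
Why: tert-Butoxide equilibrates the enolates of 1; the tertiary α-carbon (future ring C6) adds to the β-carbon of 2 (Michael addition, bond C5–C6, quaternary centre), and the α'-methylene of adduct 3 (future C2) then acylates on the ester carbon (Claisen condensation, bond C2–C3) with loss of methoxide. The closest known reaction type is the one-pot Michael–Claisen [3+3] annulation of ketones with acrylates to cyclohexane-1,3-diones, for example 4,4-dimethylcyclohexane-1,3-dione from 3-methylbutan-2-one. The ring closes by a 6-(enolendo)-exo-trig acylation. The only new stereocentre, C2 of 4, lies between two carbonyl groups, forms racemic and enolises freely, and becomes sp2 in step 2, so it needs no control. The step needs Michael addition at the isopropyl carbon and acylation at the ethyl carbon: only this pairing gives a 1,3-dione with an acidic C2–H, whose deprotonation to the potassium enolate draws the equilibria forward, whereas the opposite pairing could only close to a non-enolisable 2,2-dimethyl-1,3-dione that alkoxide reopens by retro-Claisen cleavage, and closure within one α-carbon would need a four-membered ring.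

Step 2
Reactants: 4 2,4,4-trimethylcyclohexane-1,3-dione
Product: 5 3-(2-methylpropoxy)-2,6,6-trimethylcyclohex-2-en-1-one
Conditions: i-BuOH, TsOH (cat.), toluene, reflux, Dean–Stark
Reagents that add atoms: 2-methylpropan-1-ol, CC(C)CO
Why: Acid-catalysed enol etherification of the vinylogous acid with azeotropic removal of water; the alcohol should attack the carbonyl remote from the gem-dimethyl group, so the neopentyl carbonyl remains the ketone, as in the known etherification of 4,4-dimethylcyclohexane-1,3-dione.

Step 3
Reactants: 5 3-(2-methylpropoxy)-2,6,6-trimethylcyclohex-2-en-1-one; 6 (4-bromobut-1-yn-1-yl)trimethylsilane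
Product: 9 2,4,4-trimethyl-3-[4-(trimethylsilyl)but-3-yn-1-yl]cyclohex-2-en-1-one, via Grignard reagent 7 (not isolated), via tertiary carbinol 8 (not isolated)
Conditions: 6, Mg, THF, rt; CeCl3 (anhydrous), then 5, THF, −78 to 0 °C; then 2 M HCl, THF, rt
Reagents that add atoms: water, O
Why: Stork–Danheiser alkylative carbonyl transposition: the organocerium reagent from 7 should add 1,2 to the only carbonyl of 5 with little enolisation, and acid converts carbinol 8 into the transposed enone with loss of isobutanol, which places the chain on the carbon next to the quaternary centre.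

Step 4
Reactants: 9 2,4,4-trimethyl-3-[4-(trimethylsilyl)but-3-yn-1-yl]cyclohex-2-en-1-one
Product: 10 2,4,4-trimethyl-3-[4-(trimethylsilyl)but-3-yn-1-yl]cyclohex-2-en-1-ol (racemic)
Conditions: NaBH4, CeCl3·7H2O, MeOH, 0 °C
Reagents that add atoms: none
Why: Luche reduction should reduce the enone carbonyl 1,2 only; the new carbinol centre forms racemic and is removed in step 5.

Step 5
Reactants: 10 2,4,4-trimethyl-3-[4-(trimethylsilyl)but-3-yn-1-yl]cyclohex-2-en-1-ol
Product: 11 trimethyl[4-(2,6,6-trimethylcyclohex-1-en-1-yl)but-1-yn-1-yl]silane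
Conditions: Et3SiH, TFA, CH2Cl2, −40 to −20 °C
Reagents that add atoms: none
Why: Ionic hydrogenation of an allylic alcohol: acid ionises 10 to an allyl cation with a secondary terminus (the former carbinol carbon) and a hindered tertiary terminus (the chain-bearing carbon), and Et3SiH should deliver hydride to the secondary terminus, keeping the tetrasubstituted double bond in place; the low temperature guards that alkene against protonation.

Step 6
Reactants: 11 trimethyl[4-(2,6,6-trimethylcyclohex-1-en-1-yl)but-1-yn-1-yl]silane
Product: 12 2-(but-3-yn-1-yl)-1,3,3-trimethylcyclohex-1-ene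
Conditions: K2CO3 (cat.), MeOH, rt
Reagents that add atoms: none
Why: Methoxide-mediated protodesilylation of the alkynylsilane; nothing else in 11 reacts.

Step 7
Reactants: 12 2-(but-3-yn-1-yl)-1,3,3-trimethylcyclohex-1-ene
Product: 14 (2E)-3-methyl-5-(2,6,6-trimethylcyclohex-1-en-1-yl)pent-2-enoic acid, via alkenylalane 13 (not isolated)
Conditions: Me3Al (2 equiv), Cp2ZrCl2 (20 mol %), CH2Cl2, 0 °C to rt; excess Me3Al removed in vacuo; n-BuLi, THF, −78 °C; CO2, −78 °C to rt; then 1 M HCl
Reagents that add atoms: trimethylaluminium, C[Al](C)C; carbon dioxide, O=C=O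
Why: Negishi zirconium-catalysed methylalumination adds methyl and aluminium syn across the terminal alkyne (methyl to the internal carbon), which fixes the E geometry; the alkenylalane, turned into its alanate with n-BuLi, should be carboxylated with retention, and the tetrasubstituted ring alkene does not carbometalate.

**Fragment B (alcohol 18)**

Step 8
Reactants: 15 (S)-solketal, [(4S)-2,2-dimethyl-1,3-dioxolan-4-yl]methanol
Product: 16 (4S)-4-{[(4-methoxyphenyl)methoxy]methyl}-2,2-dimethyl-1,3-dioxolane
Conditions: NaH, PMBCl, Bu4NI (cat.), THF/DMF, 0 °C to rt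
Reagents that add atoms: 4-methoxybenzyl chloride, COc1ccc(CCl)cc1
Why: Williamson etherification of the primary alkoxide; the stereocentre is not involved.

Step 9
Reactants: 16 (4S)-4-{[(4-methoxyphenyl)methoxy]methyl}-2,2-dimethyl-1,3-dioxolane
Product: 17 (2R)-3-[(4-methoxyphenyl)methoxy]propane-1,2-diol (3-O-PMB-sn-glycerol)
Conditions: AcOH/H2O (4:1), 40 °C
Reagents that add atoms: none
Why: Mild acid hydrolysis of the acetonide, which the PMB ether survives; no bond to the stereocentre breaks (the descriptor changes only through the priority rules).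

Step 10
Reactants: 17 (2R)-3-[(4-methoxyphenyl)methoxy]propane-1,2-diol
Product: 18 (2S)-2-hydroxy-3-[(4-methoxyphenyl)methoxy]propyl acetate (1-O-acetyl-3-O-PMB-sn-glycerol)
Conditions: vinyl acetate, immobilised Candida antarctica lipase B, MTBE, rt
Reagents that add atoms: vinyl acetate, CC(=O)OC=C
Why: Lipase-catalysed transesterification should acylate only the primary hydroxyl; it is irreversible (vinyl alcohol tautomerises to acetaldehyde), and the neutral medium avoids acetyl migration to O2.

**Union and end game**

Step 11
Reactants: 14 (2E)-3-methyl-5-(2,6,6-trimethylcyclohex-1-en-1-yl)pent-2-enoic acid; 18 (2S)-2-hydroxy-3-[(4-methoxyphenyl)methoxy]propyl acetate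
Product: 19 (2S)-1-(acetyloxy)-3-[(4-methoxyphenyl)methoxy]propan-2-yl (2E)-3-methyl-5-(2,6,6-trimethylcyclohex-1-en-1-yl)pent-2-enoate
Conditions: EDC·HCl, DMAP (cat.), CH2Cl2, 0 °C to rt
Reagents that add atoms: none
Why: Steglich esterification acylates the secondary hydroxyl with retention at C2 (no C–O bond at the stereocentre breaks); the mild, nearly neutral conditions should preserve the E-enoate and the primary acetate.

Step 12
Reactants: 19 (2S)-1-(acetyloxy)-3-[(4-methoxyphenyl)methoxy]propan-2-yl (2E)-3-methyl-5-(2,6,6-trimethylcyclohex-1-en-1-yl)pent-2-enoate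
Product: 20 (2S)-1-(acetyloxy)-3-hydroxypropan-2-yl (2E)-3-methyl-5-(2,6,6-trimethylcyclohex-1-en-1-yl)pent-2-enoate (target)
Conditions: DDQ, CH2Cl2/pH 7 phosphate buffer (10:1), 0 °C; rapid chromatography on boric-acid-treated silica
Reagents that add atoms: none
Why: Oxidative cleavage of the PMB ether by DDQ in buffered wet CH2Cl2 is neutral and cold, which should prevent 1,2-to-1,3 acyl migration in the diacylglycerol and leave both alkenes untouched.

**Compound list**

1 | 2-methylpentan-3-one | CCC(=O)C(C)C | starting material
2 | methyl acrylate | C=CC(=O)OC | starting material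
3 | methyl 4,4-dimethyl-5-oxoheptanoate | CCC(=O)C(C)(C)CCC(=O)OC | intermediate
4 | 2,4,4-trimethylcyclohexane-1,3-dione (racemic, enolisable) | CC1C(=O)CCC(C)(C)C1=O | intermediate
5 | 3-(2-methylpropoxy)-2,6,6-trimethylcyclohex-2-en-1-one | CC(C)COC1=C(C)C(=O)C(C)(C)CC1 | intermediate
6 | (4-bromobut-1-yn-1-yl)trimethylsilane | C[Si](C)(C)C#CCCBr | starting material
7 | [4-(trimethylsilyl)but-3-yn-1-yl]magnesium bromide | C[Si](C)(C)C#CCC[Mg]Br | intermediate
8 | 2,6,6-trimethyl-3-(2-methylpropoxy)-1-[4-(trimethylsilyl)but-3-yn-1-yl]cyclohex-2-en-1-ol (racemic) | CC(C)COC1=C(C)C(O)(CCC#C[Si](C)(C)C)C(C)(C)CC1 | intermediate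
9 | 2,4,4-trimethyl-3-[4-(trimethylsilyl)but-3-yn-1-yl]cyclohex-2-en-1-one | CC1=C(CCC#C[Si](C)(C)C)C(C)(C)CCC1=O | intermediate
10 | 2,4,4-trimethyl-3-[4-(trimethylsilyl)but-3-yn-1-yl]cyclohex-2-en-1-ol (racemic) | CC1=C(CCC#C[Si](C)(C)C)C(C)(C)CCC1O | intermediate
11 | trimethyl[4-(2,6,6-trimethylcyclohex-1-en-1-yl)but-1-yn-1-yl]silane | CC1=C(CCC#C[Si](C)(C)C)C(C)(C)CCC1 | intermediate
12 | 2-(but-3-yn-1-yl)-1,3,3-trimethylcyclohex-1-ene | C#CCCC1=C(C)CCCC1(C)C | intermediate
13 | dimethyl[(1E)-2-methyl-4-(2,6,6-trimethylcyclohex-1-en-1-yl)but-1-en-1-yl]alane | C[Al](C)/C=C(\C)CCC1=C(C)CCCC1(C)C | intermediate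
14 | (2E)-3-methyl-5-(2,6,6-trimethylcyclohex-1-en-1-yl)pent-2-enoic acid | OC(=O)/C=C(\C)CCC1=C(C)CCCC1(C)C | intermediate
15 | (S)-solketal, [(4S)-2,2-dimethyl-1,3-dioxolan-4-yl]methanol | CC1(C)OC[C@H](CO)O1 | starting material
16 | (4S)-4-{[(4-methoxyphenyl)methoxy]methyl}-2,2-dimethyl-1,3-dioxolane | CC1(C)OC[C@H](COCc2ccc(OC)cc2)O1 | intermediate
17 | (2R)-3-[(4-methoxyphenyl)methoxy]propane-1,2-diol | OC[C@H](COCc1ccc(OC)cc1)O | intermediate
18 | (2S)-2-hydroxy-3-[(4-methoxyphenyl)methoxy]propyl acetate | CC(=O)OC[C@H](COCc1ccc(OC)cc1)O | intermediate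
19 | (2S)-1-(acetyloxy)-3-[(4-methoxyphenyl)methoxy]propan-2-yl (2E)-3-methyl-5-(2,6,6-trimethylcyclohex-1-en-1-yl)pent-2-enoate | CC(=O)OC[C@H](COCc1ccc(OC)cc1)OC(=O)/C=C(\C)CCC1=C(C)CCCC1(C)C | intermediate
20 | (2S)-1-(acetyloxy)-3-hydroxypropan-2-yl (2E)-3-methyl-5-(2,6,6-trimethylcyclohex-1-en-1-yl)pent-2-enoate | CC(=O)OC[C@H](CO)OC(=O)/C=C(\C)CCC1=C(C)CCCC1(C)C | target

**Step count and risks**

Total steps: 12. Longest linear sequence: 9 (steps 1–7, 11, 12).

Steps most likely to fail:

- **Step 1.** Michael addition may run through the less substituted enolate (the ethyl α-carbon), and twofold addition or oligomerisation of the acrylate may consume material, so the annulation may deliver little dione. Fallback: the methyl group on C2 is introduced after the ring is made. Setting out from 2, the established Michael–Claisen annulation with commercial 3-methylbutan-2-one (KOtBu, THF) should give 4,4-dimethylcyclohexane-1,3-dione F1. C-methylation between the two carbonyl groups (MeI, K2CO3, acetone, reflux) then returns to the route at 4.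

- **Step 3.** The organometallic reagent may fail to add to the carbonyl flanked by the quaternary centre and the substituted enol ether, through deprotonation at the γ-methylene or simple lack of reaction. Fallback: the chain is attached by cross-coupling instead of carbonyl addition.
  - Setting out from 4, oxalyl chloride with catalytic DMF in CH2Cl2 should give 3-chloro-2,6,6-trimethylcyclohex-2-en-1-one F2.
  - Hydrogenation over Pd/C with Et3N should remove the chlorine and saturate the alkene to give 2,2,6-trimethylcyclohexan-1-one F3.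
  - LDA then PhNTf2 should give 2,6,6-trimethylcyclohex-1-en-1-yl trifluoromethanesulfonate F4.
  - Negishi coupling of F4 with [4-(trimethylsilyl)but-3-yn-1-yl]zinc bromide F5 (from 6, Zn dust, LiCl, THF) under Pd(dppf)Cl2 catalysis comes back to the route at 11, so steps 4 and 5 are no longer needed.

- **Step 5.** The allyl cation may lose a proton to give dienes, or the tetrasubstituted alkene may be protonated and reduced further. Fallback: hydride displacement under basic conditions, with no carbocation. Setting out from 10, Corey–Kim chlorination (NCS, Me2S, CH2Cl2, −20 °C) should give [4-(3-chloro-2,6,6-trimethylcyclohex-1-en-1-yl)but-1-yn-1-yl]trimethylsilane F6. LiBHEt3 in THF at 0 °C should then displace the secondary allylic chloride directly (the SN2' site is a hindered tertiary carbon) and come back to the route at 11.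

**Further compounds**

F1 | step 1 | 4,4-dimethylcyclohexane-1,3-dione | CC1(C)CCC(=O)CC1=O
F2 | step 3 | 3-chloro-2,6,6-trimethylcyclohex-2-en-1-one | CC1=C(Cl)CCC(C)(C)C1=O
F3 | step 3 | 2,2,6-trimethylcyclohexan-1-one (racemic) | CC1CCCC(C)(C)C1=O
F4 | step 3 | 2,6,6-trimethylcyclohex-1-en-1-yl trifluoromethanesulfonate | CC1=C(OS(=O)(=O)C(F)(F)F)C(C)(C)CCC1
F5 | step 3 | [4-(trimethylsilyl)but-3-yn-1-yl]zinc bromide | C[Si](C)(C)C#CCC[Zn]Br
F6 | step 5 | [4-(3-chloro-2,6,6-trimethylcyclohex-1-en-1-yl)but-1-yn-1-yl]trimethylsilane (racemic) | CC1=C(CCC#C[Si](C)(C)C)C(C)(C)CCC1Cl
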